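In this flask, the number to carry is the usable E (effective initiator), the charge of E less the charge of X: 17.4 µM.

    Z + J → Q + J, rate k1*[J]*[Z] (k1 = 92000 M⁻¹ s⁻¹)
    E + X → E.X (k2 = 3.0 × 10⁶ M⁻¹ s⁻¹)
    Z → G (k3 = 0.0069 s⁻¹)
    Z + E → J + Q (k4 = 640 M⁻¹ s⁻¹)

Z 1.0 mM; E 2 mol%; X 2.6 µM; time 2.0 s

* average number of monomer units in a chain (chains begun, living or dead) at 2.0 s
* part of the Z that has reacted at 2.0 s

- the average divides the monomer in chains by the number of chains begun, living and dead together
- run time (flask): 2.0 s

Start with X. Its charge is small, but k2 is large, so X lasts about 16.7 ms beside E at its charge, far shorter than the 1.56 s that E lasts beside Z at its charge. The crossing lies at cX = 0.213 µM, where X and Z at its charge take E equally fast. The flask starts above it, so in my reckoning each X costs one E.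

Next comes step 4. With cZ held at its charge, it turns the usable E into 12.6 µM of J by 2.0 s. But cZ falls, so my figure stands high, and my reckoning stops there.

The forecast gives 70.6 and 71.2%, and its ground is the same split of E, “which leaves 20 − 2.6 = 17.4 µM of E for initiation”.

The flask gives 70.6 and 71.2%. At 2.00 s, its J and remaining E add up to 17.4 µM, which matches the usable E, while X stands at 0% and E.X at 0.00260 mM. Now take the neighbour charged with 3.4 mol% of E. Its usable E is 31.4 µM, and its J and remaining E add up to 31.4 µM. That neighbour holds 0.0155 mM of J, reaches 87.1% of Z reacted, and gives a dp of 55.6.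

Its constants are made up; the flask was simulated.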